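**Labels:** ring A is the ring with one free OH. Ring B is the ring with two OH groups flanking the ether oxygen and the carbinol para to it. Chain carbons run C1′ (carbinol, on ring B) to C14′ (on ring A). The target is (1′R, 8′Z).

**Assumption:** 7-iodohept-1-ene and vinyl bromide (THF solution) are taken as catalogue items; the Ph-Pybox antipode that gives the (R)-boronic ester is fixed by a small test run, because the sense of induction could not be assigned with certainty here.

## Retrosynthetic overview

1. Target ⇐ its ring B bis-MOM ether; the 22-membered ring is the only ring built and is closed second to last by Z-selective RCM at C8′=C9′.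
2. RCM diene ⇐ ring B arene C2–H + ring A resorcinol O–H: diaryl ether by directed lithiation and copper-mediated oxidative C–O coupling.
3. Ring B carbinol fragment ⇐ aryl–Bpin + vinyl + 7-iodohept-1-ene: Ni-catalysed enantioselective conjunctive coupling, whose 1,2-aryl shift from boron to carbon makes the Ar–C1′ bond and the (R) centre; C–B oxidation gives the alcohol.
4. Ring A fragment ⇐ the same aryl–Bpin + 7-iodohept-1-ene (Cu-catalysed sp2–sp3 coupling), then MOM removal.
5. Common aryl–Bpin ⇐ resorcinol (MOM protection, Ir-catalysed C5–H borylation); both benzene rings come from resorcinol.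

## Route

**Step 1**
Reactants: 1 resorcinol (benzene-1,3-diol)
Product: 2 1,3-bis(methoxymethoxy)benzene
Conditions: NaH (2.4 equiv), MOMCl (2.4 equiv), DMF, 0 °C → rt
Reagents that add atoms: chloromethyl methyl ether, COCCl
Why: Williamson-type O-alkylation of the bis-phenoxide (MOM protection); the MOM groups later direct lithiation to C2 and are removable without strong acid.

**Step 2**
Reactants: 2 1,3-bis(methoxymethoxy)benzene
Product: 3 2-[3,5-bis(methoxymethoxy)phenyl]-4,4,5,5-tetramethyl-1,3,2-dioxaborolane
Conditions: B2pin2 (0.6 equiv), [Ir(OMe)(cod)]2 (1.5 mol%), 4,4′-di-tert-butyl-2,2′-bipyridine (3 mol%), THF, 80 °C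
Reagents that add atoms: bis(pinacolato)diboron, CC1(C)OB(OC1(C)C)B1OC(C)(C)C(C)(C)O1
Why: Sterically controlled iridium-catalysed aromatic C–H borylation; C5–H is the only C–H without an ortho substituent, so a 1,3-disubstituted arene gives the 5-boryl product.

**Step 3**
Reactants: 3 2-[3,5-bis(methoxymethoxy)phenyl]-4,4,5,5-tetramethyl-1,3,2-dioxaborolane; 4 7-iodohept-1-ene
Product: 5 1-(hept-6-en-1-yl)-3,5-bis(methoxymethoxy)benzene
Conditions: CuI (10 mol%), LiOtBu (2 equiv), DMF, 60 °C
Reagents that add atoms: none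
Why: Copper-catalysed Suzuki–Miyaura-type sp2–sp3 coupling of the tert-butoxide-activated aryl boronate with a primary alkyl iodide; the remote terminal alkene and the MOM ethers are inert, and this installs C9′–C14′ on ring A.

**Step 4**
Reactants: 5 1-(hept-6-en-1-yl)-3,5-bis(methoxymethoxy)benzene
Product: 6 5-(hept-6-en-1-yl)benzene-1,3-diol
Conditions: conc. HCl (cat.), MeOH, 50 °C
Reagents that add atoms: none
Why: Acid-catalysed acetal exchange (MOM cleavage) to methanol; the substrate has no acid-sensitive group besides the acetals.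

**Step 5**
Reactants: 3 2-[3,5-bis(methoxymethoxy)phenyl]-4,4,5,5-tetramethyl-1,3,2-dioxaborolane; 7 vinyl bromide (bromoethene); 4 7-iodohept-1-ene
Product: 11 (1R)-1-[3,5-bis(methoxymethoxy)phenyl]non-8-en-1-ol, via vinyllithium 8 (not isolated), via lithium aryl(vinyl)borate complex 9 (not isolated), via benzylic pinacol boronic ester 10 (not isolated)
Conditions: 7 (1.1 equiv), t-BuLi (2.1 equiv), Et2O, –78 °C; add 3, –78 °C → rt; evaporate, THF; NiBr2·glyme (10 mol%), Ph-Pybox (12 mol%, antipode giving (R)-10), 4 (1.5 equiv), rt, 18 h; then 3 M NaOH, 30% H2O2, 0 °C → rt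
Reagents that add atoms: hydrogen peroxide, OO
Why: Nickel-catalysed enantioselective conjunctive cross-coupling: the alkylnickel species formed from 4 binds the vinyl group of borate 9 and triggers a 1,2-aryl shift from boron to the α-carbon (1,2-metallate rearrangement), which forms Ar–C1′ and C2′–C3′ and sets C1′ as (R) under ligand control; peroxide oxidation of the C–B bond proceeds with retention.

**Step 6**
Reactants: 11 (1R)-1-[3,5-bis(methoxymethoxy)phenyl]non-8-en-1-ol; 6 5-(hept-6-en-1-yl)benzene-1,3-diol
Product: 15 (1R)-1-[4-[3-(hept-6-en-1-yl)-5-hydroxyphenoxy]-3,5-bis(methoxymethoxy)phenyl]non-8-en-1-ol, via C2-lithiated lithium alkoxide 12 (not isolated), via dilithium resorcinolate 13 (not isolated), via lithium aryl(aryloxo)cuprate 14 (not isolated)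
Conditions: 11, n-BuLi (2.1 equiv), THF, 0 °C, 1 h; CuCl·2LiCl (1.05 equiv), –50 °C; add 13 [from 6 (2.0 equiv), n-BuLi (4.0 equiv), THF–DMPU, 0 °C]; 3,3′,5,5′-tetra-tert-butyl-4,4′-diphenoquinone (1.2 equiv), –78 → –30 °C; AcOH quench
Reagents that add atoms: none
Why: Proposed new method: directed ortho-lithiation puts lithium at C2 between the two MOM-oxy groups (cooperative direction, as in 3,5-dialkoxybenzyl alkoxides), transmetalation gives an arylcopper that binds the phenoxide as a heteroleptic aryl(aryloxo)cuprate, and two-electron oxidation by the non-electrophilic quinone gives a trivalent copper aryl aryloxide that reductively eliminates the hindered diaryl ether C–O bond, while homocoupling is disfavoured because it would give a tetra-ortho-alkoxy biaryl; the closest known reactions are the quinone-mediated oxidative amination of lithium amidocuprates and the C–O reductive elimination of Chan–Lam couplings, and the stereocentre is a spectator.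

**Step 7**
Reactants: 15 (1R)-1-[4-[3-(hept-6-en-1-yl)-5-hydroxyphenoxy]-3,5-bis(methoxymethoxy)phenyl]non-8-en-1-ol
Product: 16 (1′R,8′Z)-macrocycle, the target with both ring B phenols as MOM ethers (22-membered meta,para-bridged diaryl ether; ring A OH and C1′ OH free)
Conditions: Ru(NO3)(=CH-C6H4-2-OiPr)(C,C-cyclometalated 1-adamantyl-3-(2,6-diisopropylphenyl)imidazolidin-2-ylidene) (7.5 mol%), ClCH2CH2Cl (3 mM), 60 °C, static vacuum
Reagents that add atoms: none
Why: Z-selective ring-closing metathesis; the chelated carbene forces a side-bound, all-syn metallacyclobutane so the cis olefin forms under kinetic control, with high dilution and ethene removal favouring the 22-membered ring over oligomers.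

**Step 8**
Reactants: 16 (1′R,8′Z)-macrocycle with ring B bis-MOM ether
Product: 17 CNP0316989.2, the (1′R,8′Z)-macrocyclic triphenol carbinol (target)
Conditions: Me3SiOTf (6 equiv), 2,2′-bipyridyl (9 equiv), CH3CN, 0 °C → rt; then H2O
Reagents that add atoms: none
Why: Silyl triflate/bipyridyl MOM cleavage: the aryl MOM ethers are converted through a pyridinium intermediate into aryl silyl ethers that water hydrolyses, and these buffered non-protic conditions avoid ionising the p-aryloxybenzylic (R)-carbinol and leave the Z-olefin untouched.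

## Compound list

1 | resorcinol (benzene-1,3-diol) | Oc1cccc(O)c1 | starting material
2 | 1,3-bis(methoxymethoxy)benzene | COCOc1cccc(OCOC)c1 | intermediate
3 | 2-[3,5-bis(methoxymethoxy)phenyl]-4,4,5,5-tetramethyl-1,3,2-dioxaborolane | COCOc1cc(cc(OCOC)c1)B1OC(C)(C)C(C)(C)O1 | intermediate
4 | 7-iodohept-1-ene | ICCCCCC=C | starting material
5 | 1-(hept-6-en-1-yl)-3,5-bis(methoxymethoxy)benzene | COCOc1cc(CCCCCC=C)cc(OCOC)c1 | intermediate
6 | 5-(hept-6-en-1-yl)benzene-1,3-diol | Oc1cc(CCCCCC=C)cc(O)c1 | intermediate
7 | vinyl bromide (bromoethene) | BrC=C | starting material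
8 | vinyllithium | [Li]C=C | intermediate
9 | lithium [3,5-bis(methoxymethoxy)phenyl](vinyl)(pinacolato)borate | [Li+].C=C[B-]1(OC(C)(C)C(C)(C)O1)c1cc(OCOC)cc(OCOC)c1 | intermediate
10 | 2-[(1R)-1-[3,5-bis(methoxymethoxy)phenyl]non-8-en-1-yl]-4,4,5,5-tetramethyl-1,3,2-dioxaborolane | COCOc1cc(cc(OCOC)c1)[C@H](B1OC(C)(C)C(C)(C)O1)CCCCCCC=C | intermediate
11 | (1R)-1-[3,5-bis(methoxymethoxy)phenyl]non-8-en-1-ol | COCOc1cc(cc(OCOC)c1)[C@H](O)CCCCCCC=C | intermediate
12 | lithium (1R)-1-[4-lithio-3,5-bis(methoxymethoxy)phenyl]non-8-en-1-olate | [Li]c1c(OCOC)cc(cc1OCOC)[C@H](O[Li])CCCCCCC=C | intermediate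
13 | dilithium 5-(hept-6-en-1-yl)benzene-1,3-diolate | [Li+].[Li+].[O-]c1cc(CCCCCC=C)cc([O-])c1 | intermediate
14 | trilithium aryl(aryloxo)cuprate: copper bound to ring B C2 and to one ring A oxygen, with the C1′ alkoxide and the second ring A phenoxide as lithium salts, (1′R) | [Li+].[Li+].[Li+].[O-]c1cc(CCCCCC=C)cc(O[Cu-]c2c(OCOC)cc(cc2OCOC)[C@H]([O-])CCCCCCC=C)c1 | intermediate
15 | (1R)-1-[4-[3-(hept-6-en-1-yl)-5-hydroxyphenoxy]-3,5-bis(methoxymethoxy)phenyl]non-8-en-1-ol | C=CCCCCCc1cc(O)cc(Oc2c(OCOC)cc(cc2OCOC)[C@H](O)CCCCCCC=C)c1 | intermediate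
16 | (1′R,8′Z)-22-membered diaryl ether macrocycle, ring B bis-MOM ether of the target | Oc1cc2cc(c1)Oc1c(OCOC)cc(cc1OCOC)[C@H](O)CCCCCC/C=C\CCCCC2 | intermediate
17 | CNP0316989.2: (1′R,8′Z)-22-membered diaryl ether macrocycle; ring A 5-hydroxy-1,3-phenylene, ring B 2,6-dihydroxy-1,4-phenylene, chain CH(OH)–(CH2)6–CH=CH–(CH2)5 | Oc1cc2cc(c1)Oc1c(O)cc(cc1O)[C@H](O)CCCCCC/C=C\CCCCC2 | target

## Step count and risks

Total steps: 8. Longest linear sequence: 7 (steps 1, 2, 3, 4, 6, 7, 8).

**Step 5 (yield and enantioselectivity of the conjunctive coupling with this electron-rich aryl boronate).** The fallback keeps a 1,2-shift from boron to carbon but makes it stereospecific instead of catalyst-controlled. It sets out from 4 and 3 and comes back at 11 through 10.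
- Iodide 4 is exchanged with t-BuLi (Et2O–pentane, –78 °C) to hept-6-en-1-yllithium F1, which opens ethylene oxide to give non-8-en-1-ol F2.
- Carbamoylation (N,N-diisopropylcarbamoyl chloride, Et3N, CH2Cl2, reflux) gives non-8-en-1-yl N,N-diisopropylcarbamate F3.
- s-BuLi/(–)-sparteine (Et2O, –78 °C) removes the pro-S proton to give the (S)-α-lithiated carbamate F4, which adds to 3 with retention to give the (S)-boronate complex F5.
- On warming with MgBr2·OEt2 the aryl group shifts with inversion and expels the carbamate, giving 10; NaOH/H2O2 then gives 11.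

**Step 6 (the new oxidative C–O coupling).** Possible failures are protonation or oxygenation of the arylcopper, direct oxidation of the electron-rich resorcinolate, or interference by the C1′ alkoxide. The fallback is known chemistry in two steps. It sets out from 11: the same lithiation to 12 is quenched with 1,2-diiodoethane to give (1R)-1-[4-iodo-3,5-bis(methoxymethoxy)phenyl]non-8-en-1-ol F6. Ullmann diaryl ether coupling of F6 with 6 (3 equiv; CuI 20 mol%, picolinic acid 40 mol%, K3PO4, DMSO, 90 °C) comes back at 15.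

**Step 7 (Z-selectivity and catalyst lifetime with the free phenol; oligomerisation).** The fallback replaces kinetic Z-selection by a stereoretentive sequence. It sets out from 15: cross-metathesis with excess (Z)-but-2-ene using Ru(=CH-C6H4-2-OiPr)(3,6-Cl2C6H2S2)(1,3-dimesitylimidazolidin-2-ylidene) caps both termini to give the bis-(Z)-prop-1-enyl diene F7. Ring closure of F7 with the same catalyst at 3 mM under vacuum retains the cis geometry and comes back at 16.

## Further compounds

F1 | step 5 | hept-6-en-1-yllithium | [Li]CCCCCC=C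
F2 | step 5 | non-8-en-1-ol | OCCCCCCCC=C
F3 | step 5 | non-8-en-1-yl N,N-diisopropylcarbamate | C=CCCCCCCCOC(=O)N(C(C)C)C(C)C
F4 | step 5 | (1S)-1-lithionon-8-en-1-yl N,N-diisopropylcarbamate (sparteine-bound) | [Li][C@@H](CCCCCCC=C)OC(=O)N(C(C)C)C(C)C
F5 | step 5 | lithium [3,5-bis(methoxymethoxy)phenyl][(1S)-1-(N,N-diisopropylcarbamoyloxy)non-8-en-1-yl](pinacolato)borate | [Li+].C=CCCCCCC[C@@H](OC(=O)N(C(C)C)C(C)C)[B-]1(OC(C)(C)C(C)(C)O1)c1cc(OCOC)cc(OCOC)c1
F6 | step 6 | (1R)-1-[4-iodo-3,5-bis(methoxymethoxy)phenyl]non-8-en-1-ol | COCOc1cc(cc(OCOC)c1I)[C@H](O)CCCCCCC=C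
F7 | step 7 | (1R,9Z)-1-[4-[3-hydroxy-5-[(6Z)-oct-6-en-1-yl]phenoxy]-3,5-bis(methoxymethoxy)phenyl]dec-8-en-1-ol | C/C=C\CCCCCc1cc(O)cc(Oc2c(OCOC)cc(cc2OCOC)[C@H](O)CCCCCC/C=C\C)c1
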